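**Plan**
- Retrosynthesis: the O–S bond of the sulfate and the four benzyl ethers are cut first. The C2=C3 double bond is then taken back to a 2,3-dihydroflavonol and the O1–C2 bond to a chalcone epoxide. The oxirane is cut at C2–C3 and C3–O into a ring A chloromethyl ketone and 4-(benzyloxy)benzaldehyde, and the C4–C4a bond into an aryllithium and a chloroacetamide.
- Enabling feature: in ring C, C2 (bonded to ring B and O1) and C3 (bonded to the sulfated oxygen) are neighbouring oxygen-bearing carbons beside the C4 carbonyl, which is a masked α,β-epoxy ketone. The oxygen at C5, ortho to the C4a–C4 bond, is the substituent that sends oxidative chalcone cyclisation to aurones, so O3 is better brought in as the aldehyde oxygen.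
- Forward: ring A is benzylated, converted into the phenol, MOM-protected and chloroacetylated. The Darzens step joins ring B and forms the oxirane. Acid then closes the six-membered ring C by opening the oxirane at C2, and dehydrogenation, sulfation of the only free hydroxyl and hydrogenolysis finish the route.
- Stereochemistry: the target has no stereocentre. The trans relationship in the epoxide and the dihydroflavonol is relative only, both are racemic with one enantiomer drawn, and both centres are erased in step 7.

Key step: step 5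

Assumption: the target is drawn as the free hydrogen sulfate, which hydrolyses autocatalytically, so the sulfate is carried as its sodium salt and protonated only in the last operation, cold, just before freeze-drying.

**Step 1**
Reactants: 1 3,4,5-trihydroxybenzaldehyde
Product: 2 3,4,5-tris(benzyloxy)benzaldehyde
Conditions: BnBr (3.5 equiv), K2CO3, DMF, 60 °C, N2
Reagents that add atoms: benzyl bromide, BrCc1ccccc1
Why: Williamson ether synthesis, in which the three phenoxides are alkylated by the benzylic bromide while the aldehyde is inert to carbonate and exclusion of air protects the pyrogallol unit until it is capped.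

**Step 2**
Reactants: 2 3,4,5-tris(benzyloxy)benzaldehyde
Product: 4 3,4,5-tris(benzyloxy)phenol, via aryl formate 3 (not isolated)
Conditions: mCPBA, CH2Cl2, 0 °C → rt; aq. NaHCO3 wash; then K2CO3 (cat.), MeOH, rt
Reagents that add atoms: 3-chloroperoxybenzoic acid, O=C(OO)c1cccc(Cl)c1
Why: Baeyer–Villiger (Dakin-type) oxidation, in which the electron-rich trialkoxyaryl group migrates in preference to hydrogen to give formate 3, which methanol then transesterifies to the phenol.

**Step 3**
Reactants: 4 3,4,5-tris(benzyloxy)phenol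
Product: 5 1,2,3-tris(benzyloxy)-5-(methoxymethoxy)benzene
Conditions: MOMCl, i-Pr2NEt, CH2Cl2, 0 °C → rt
Reagents that add atoms: chloromethyl methyl ether, COCCl
Why: O-alkylation of the phenol with an α-chloro ether (MOM acetal formation) installs a group that directs lithiation, survives base and can later be removed by acid beside benzyl ethers.

**Step 4**
Reactants: 5 1,2,3-tris(benzyloxy)-5-(methoxymethoxy)benzene; 6 2-chloro-N-methoxy-N-methylacetamide
Product: 9 2-chloro-1-[2,3,4-tris(benzyloxy)-6-(methoxymethoxy)phenyl]ethan-1-one, via aryllithium 7 (not isolated), via lithium hemiaminal adduct 8 (not isolated)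
Conditions: n-BuLi (1.1 equiv), THF, −20 → 0 °C; then 6, −78 → −20 °C; AcOH quench
Reagents that add atoms: none
Why: Directed ortho-metalation followed by Weinreb ketone synthesis, in which the ring C–H flanked by OMOM and OBn is the most acidic and chelation-directed site (the two such sites are equivalent by symmetry) and the chelated adduct 8 persists until the quench, so the chloro ketone never meets the aryllithium.

**Step 5**
Reactants: 9 2-chloro-1-[2,3,4-tris(benzyloxy)-6-(methoxymethoxy)phenyl]ethan-1-one; 10 4-(benzyloxy)benzaldehyde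
Product: 12 rac-[(2S,3R)-3-[4-(benzyloxy)phenyl]oxiran-2-yl][2,3,4-tris(benzyloxy)-6-(methoxymethoxy)phenyl]methanone (trans-epoxy ketone), via chlorohydrin alkoxide 11 (not isolated)
Conditions: NaOH (2 M aq., 1.3 equiv), EtOH–THF, 0 °C → rt
Reagents that add atoms: none
Why: Base removes a proton from the CH2Cl group of 9, the resulting carbanion adds reversibly to the aldehyde carbon of 10 (new C–C bond, the later C2–C3), and the anti aldolate 11 closes the oxirane by internal SN2 displacement of chloride (new C–O bond, 3-exo-tet), so the aldehyde oxygen becomes the future O3. This is a Darzens condensation of a phenacyl chloride with an aromatic aldehyde, a standard entry to trans-chalcone oxides. The two new stereocentres are fixed relative to each other only: since the aldol addition is reversible and the anti aldolate reaches the anti-periplanar O–C–C–Cl geometry with aroyl and aryl held apart, the trans-epoxide should predominate, as the racemate. The selectivity the step needs is chemoselectivity, and it is secured by the two ortho substituents of ring A, which twist and shield the ketone carbonyl against self-condensation and hydroxide addition, and by the absence of any α′-hydrogen that could open a Favorskii pathway. The diastereomer ratio carries no weight, because both centres are removed in step 7.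

**Step 6**
Reactants: 12 trans-epoxy ketone
Product: 14 rac-(2S,3S)-5,6,7-tris(benzyloxy)-2-[4-(benzyloxy)phenyl]-3-hydroxy-2,3-dihydro-4H-chromen-4-one (trans-dihydroflavonol), via phenol epoxide 13 (not isolated)
Conditions: conc. HCl (cat.), MeOH–THF, 55 °C
Reagents that add atoms: none
Why: Acid-catalysed cleavage of the MOM acetal frees phenol 13, whose hydroxyl opens the protonated oxirane at the benzylic carbon (future C2), where the 4-benzyloxyphenyl group stabilises positive charge; this 6-endo epoxide opening with inversion is the standard acid cyclisation of 2'-O-protected chalcone epoxides to dihydroflavonols, C3 keeps its epoxide configuration, and the relative configuration is immaterial for what follows.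

**Step 7**
Reactants: 14 trans-dihydroflavonol
Product: 15 5,6,7-tris(benzyloxy)-2-[4-(benzyloxy)phenyl]-3-hydroxy-4H-chromen-4-one
Conditions: I2 (1.2 equiv), KOAc, AcOH, 100 °C; aq. Na2S2O3 work-up
Reagents that add atoms: none
Why: Iodine–acetate dehydrogenation of a dihydroflavonol, in which enolisation of the C4 ketone toward C3 lets iodine oxidise the α-hydroxy ketone and loss of the C2 hydrogen gives the conjugated 3-hydroxy-4-pyranone, while acetate takes up the HI so that the benzyl ethers are spared; both stereocentres disappear here.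

**Step 8**
Reactants: 15 5,6,7-tris(benzyloxy)-2-[4-(benzyloxy)phenyl]-3-hydroxy-4H-chromen-4-one
Product: 17 sodium 5,6,7-tris(benzyloxy)-2-[4-(benzyloxy)phenyl]-4-oxo-4H-chromen-3-yl sulfate, via pyridinium sulfate 16 (not isolated)
Conditions: SO3·pyridine (5 equiv), pyridine, 60 °C; then aq. NaHCO3
Reagents that add atoms: sulfur trioxide–pyridine complex, [O-]S(=O)(=O)[n+]1ccccc1; sodium hydrogencarbonate, [Na+].OC([O-])=O
Why: O-Sulfonation with a sulfur trioxide–amine complex needs no site selectivity because the 3-hydroxyl is the only free hydroxyl of 15, and exchange to the sodium salt removes pyridine before the hydrogenation and keeps the monoester stable.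

**Step 9**
Reactants: 17 sodium 5,6,7-tris(benzyloxy)-2-[4-(benzyloxy)phenyl]-4-oxo-4H-chromen-3-yl sulfate
Product: 19 5,6,7-trihydroxy-2-(4-hydroxyphenyl)-4-oxo-4H-chromen-3-yl hydrogen sulfate (target), via target sodium salt 18 (not isolated)
Conditions: H2 (1 atm), Pd/C (10 wt% Pd), MeOH–THF, rt; filter under Ar; then aq. HCl (1.0 equiv), 0 °C; C18 desalting, freeze-drying
Reagents that add atoms: none
Why: Catalytic hydrogenolysis cleaves the four benzylic C–O bonds while the sulfate monoester anion and the pyranone double bond are untouched under neutral conditions, and one equivalent of cold acid then protonates the sulfate to the drawn hydrogen sulfate.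

**Compound list**
1 | 3,4,5-trihydroxybenzaldehyde | O=Cc1cc(O)c(O)c(O)c1 | starting material
2 | 3,4,5-tris(benzyloxy)benzaldehyde | O=Cc1cc(OCc2ccccc2)c(OCc2ccccc2)c(OCc2ccccc2)c1 | intermediate
3 | aryl formate: 3,4,5-tris(benzyloxy)phenyl formate | O=COc1cc(OCc2ccccc2)c(OCc2ccccc2)c(OCc2ccccc2)c1 | intermediate
4 | 3,4,5-tris(benzyloxy)phenol | Oc1cc(OCc2ccccc2)c(OCc2ccccc2)c(OCc2ccccc2)c1 | intermediate
5 | 1,2,3-tris(benzyloxy)-5-(methoxymethoxy)benzene | COCOc1cc(OCc2ccccc2)c(OCc2ccccc2)c(OCc2ccccc2)c1 | intermediate
6 | 2-chloro-N-methoxy-N-methylacetamide | CON(C)C(=O)CCl | starting material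
7 | aryllithium: [2,3,4-tris(benzyloxy)-6-(methoxymethoxy)phenyl]lithium | [Li]c1c(OCOC)cc(OCc2ccccc2)c(OCc2ccccc2)c1OCc1ccccc1 | intermediate
8 | lithium hemiaminal adduct: lithium 2-chloro-1-[methoxy(methyl)amino]-1-[2,3,4-tris(benzyloxy)-6-(methoxymethoxy)phenyl]ethan-1-olate (racemic) | [Li+].[O-]C(CCl)(N(C)OC)c1c(OCOC)cc(OCc2ccccc2)c(OCc2ccccc2)c1OCc1ccccc1 | intermediate
9 | 2-chloro-1-[2,3,4-tris(benzyloxy)-6-(methoxymethoxy)phenyl]ethan-1-one | O=C(CCl)c1c(OCOC)cc(OCc2ccccc2)c(OCc2ccccc2)c1OCc1ccccc1 | intermediate
10 | 4-(benzyloxy)benzaldehyde | O=Cc1ccc(OCc2ccccc2)cc1 | starting material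
11 | chlorohydrin alkoxide: sodium (1R,2R)-1-[4-(benzyloxy)phenyl]-2-chloro-3-oxo-3-[2,3,4-tris(benzyloxy)-6-(methoxymethoxy)phenyl]propan-1-olate (anti aldolate, racemic, one enantiomer drawn) | O=C(c1c(OCOC)cc(OCc2ccccc2)c(OCc2ccccc2)c1OCc1ccccc1)[C@H](Cl)[C@H]([O-])c1ccc(OCc2ccccc2)cc1.[Na+] | intermediate
12 | trans-epoxy ketone: [(2S,3R)-3-[4-(benzyloxy)phenyl]oxiran-2-yl][2,3,4-tris(benzyloxy)-6-(methoxymethoxy)phenyl]methanone (racemic, one enantiomer drawn) | O=C(c1c(OCOC)cc(OCc2ccccc2)c(OCc2ccccc2)c1OCc1ccccc1)[C@H]1O[C@@H]1c1ccc(OCc2ccccc2)cc1 | intermediate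
13 | phenol epoxide: [(2S,3R)-3-[4-(benzyloxy)phenyl]oxiran-2-yl][2,3,4-tris(benzyloxy)-6-hydroxyphenyl]methanone (racemic, one enantiomer drawn) | O=C(c1c(O)cc(OCc2ccccc2)c(OCc2ccccc2)c1OCc1ccccc1)[C@H]1O[C@@H]1c1ccc(OCc2ccccc2)cc1 | intermediate
14 | trans-dihydroflavonol: (2S,3S)-5,6,7-tris(benzyloxy)-2-[4-(benzyloxy)phenyl]-3-hydroxy-2,3-dihydro-4H-chromen-4-one (racemic, one enantiomer drawn) | O=C1c2c(OCc3ccccc3)c(OCc3ccccc3)c(OCc3ccccc3)cc2O[C@@H](c2ccc(OCc3ccccc3)cc2)[C@@H]1O | intermediate
15 | 5,6,7-tris(benzyloxy)-2-[4-(benzyloxy)phenyl]-3-hydroxy-4H-chromen-4-one | O=c1c(O)c(-c2ccc(OCc3ccccc3)cc2)oc2cc(OCc3ccccc3)c(OCc3ccccc3)c(OCc3ccccc3)c12 | intermediate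
16 | pyridinium sulfate: pyridinium 5,6,7-tris(benzyloxy)-2-[4-(benzyloxy)phenyl]-4-oxo-4H-chromen-3-yl sulfate | O=c1c(OS(=O)(=O)[O-])c(-c2ccc(OCc3ccccc3)cc2)oc2cc(OCc3ccccc3)c(OCc3ccccc3)c(OCc3ccccc3)c12.c1cc[nH+]cc1 | intermediate
17 | sodium 5,6,7-tris(benzyloxy)-2-[4-(benzyloxy)phenyl]-4-oxo-4H-chromen-3-yl sulfate | O=c1c(OS(=O)(=O)[O-])c(-c2ccc(OCc3ccccc3)cc2)oc2cc(OCc3ccccc3)c(OCc3ccccc3)c(OCc3ccccc3)c12.[Na+] | intermediate
18 | target sodium salt: sodium 5,6,7-trihydroxy-2-(4-hydroxyphenyl)-4-oxo-4H-chromen-3-yl sulfate | O=c1c(OS(=O)(=O)[O-])c(-c2ccc(O)cc2)oc2cc(O)c(O)c(O)c12.[Na+] | intermediate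
19 | 5,6,7-trihydroxy-2-(4-hydroxyphenyl)-4-oxo-4H-chromen-3-yl hydrogen sulfate | O=c1c(OS(=O)(=O)O)c(-c2ccc(O)cc2)oc2cc(O)c(O)c(O)c12 | target

**Step count**
Total: 9 steps. Longest linear sequence: 9 steps (1 → 19); compounds 6 and 10 are purchased and enter in steps 4 and 5.

**Steps most likely to fail**

1. Step 5 (Darzens condensation). The hindered, electron-rich chloro ketone may add only slowly to the deactivated 4-alkoxybenzaldehyde. Hydroxide substitution of chloride, return of the aldolate to its components and base degradation of the epoxide would then consume material.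
Fallback: the epoxide oxygen is supplied by peroxide instead of the aldehyde. Setting out from 5, lithiation as in step 4 and quenching with N-methoxy-N-methylacetamide should give the methyl ketone 1-[2,3,4-tris(benzyloxy)-6-(methoxymethoxy)phenyl]ethan-1-one F1. Claisen–Schmidt condensation of F1 with 10 (KOH, EtOH–THF, rt) should give the chalcone (E)-3-[4-(benzyloxy)phenyl]-1-[2,3,4-tris(benzyloxy)-6-(methoxymethoxy)phenyl]prop-2-en-1-one F2. Weitz–Scheffer epoxidation of F2 (H2O2, NaOH, MeOH–THF, 0 °C → rt) should return the route at the trans-epoxy ketone 12. Because the 2'-oxygen stays masked as the MOM ether, no phenoxide is present to divert the epoxide to an aurone.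

2. Step 4 (ortho-lithiation and chloroacetylation). Metalation at a benzylic OCH2 group, followed by Wittig rearrangement, may compete with ring lithiation at the temperature that deprotonation requires.
Fallback: the aryllithium is made by halogen–lithium exchange instead of deprotonation. Setting out from 5, NBS in MeCN at 0 °C should brominate one of the two equivalent free ring positions to give 1,2,3-tris(benzyloxy)-4-bromo-5-(methoxymethoxy)benzene F3. Treatment of F3 with n-BuLi in THF at −78 °C exchanges bromine for lithium faster than any benzylic deprotonation. The route is rejoined at aryllithium 7, which is acylated with 6 as in step 4 to give 9.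

3. Step 8 (sulfation). O-Sulfonation of the hydrogen-bonded, weakly nucleophilic 3-hydroxyl may stay incomplete, and the sulfate may be lost by hydrolysis while the polar salt is purified.
Fallback: the sulfate is introduced as a neutral, chromatographable diester. Setting out from 15, 2,2,2-trichloroethyl chlorosulfate with Et3N and DMAP in THF should give 5,6,7-tris(benzyloxy)-2-[4-(benzyloxy)phenyl]-4-oxo-4H-chromen-3-yl 2,2,2-trichloroethyl sulfate F4. Reductive fragmentation of the trichloroethyl group with Zn dust and HCO2NH4 in MeOH–THF should give ammonium 5,6,7-tris(benzyloxy)-2-[4-(benzyloxy)phenyl]-4-oxo-4H-chromen-3-yl sulfate F5. Work-up of F5 with aqueous NaHCO3 returns the route at sodium salt 17, which then enters step 9 unchanged.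

**Further compounds**
F1 | step 5 | 1-[2,3,4-tris(benzyloxy)-6-(methoxymethoxy)phenyl]ethan-1-one | CC(=O)c1c(OCOC)cc(OCc2ccccc2)c(OCc2ccccc2)c1OCc1ccccc1
F2 | step 5 | (E)-3-[4-(benzyloxy)phenyl]-1-[2,3,4-tris(benzyloxy)-6-(methoxymethoxy)phenyl]prop-2-en-1-one | O=C(/C=C/c1ccc(OCc2ccccc2)cc1)c1c(OCOC)cc(OCc2ccccc2)c(OCc2ccccc2)c1OCc1ccccc1
F3 | step 4 | 1,2,3-tris(benzyloxy)-4-bromo-5-(methoxymethoxy)benzene | Brc1c(OCOC)cc(OCc2ccccc2)c(OCc2ccccc2)c1OCc1ccccc1
F4 | step 8 | 5,6,7-tris(benzyloxy)-2-[4-(benzyloxy)phenyl]-4-oxo-4H-chromen-3-yl 2,2,2-trichloroethyl sulfate | O=c1c(OS(=O)(=O)OCC(Cl)(Cl)Cl)c(-c2ccc(OCc3ccccc3)cc2)oc2cc(OCc3ccccc3)c(OCc3ccccc3)c(OCc3ccccc3)c12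
F5 | step 8 | ammonium 5,6,7-tris(benzyloxy)-2-[4-(benzyloxy)phenyl]-4-oxo-4H-chromen-3-yl sulfate | O=c1c(OS(=O)(=O)[O-])c(-c2ccc(OCc3ccccc3)cc2)oc2cc(OCc3ccccc3)c(OCc3ccccc3)c(OCc3ccccc3)c12.[NH4+]
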